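The cyclohexene ring (C1 aroyl, C2 prenyl, C3 methyl, C6 phenyl) is disconnected between C2, the allylic methine lying β to the aryl ketone, and C3, the methyl-bearing alkene carbon. Because C2 is the β-carbon of the C1 aroyl unit and C3 is vinylic, a (Z)-vinyl iodide and an (E)-α-alkylidene ketone held in one acyclic chain are joined by a 6-endo vinyl-radical conjugate addition. This one operation closes the carbocycle, leaves the C3=C4 alkene in place and sets C2 and C1 relative to the C6 phenyl stereocentre, installed earlier by an organocatalytic Mukaiyama–Michael addition. The precursor already carries the benzofuran and the prenyl chain.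

Key step: step 9

Remark: compounds 1, 2, 8 and 11 are taken as commercial.
Remark: the sense of induction in step 5 is assigned from the usual face-shielding model of the imidazolidinone; the mirror-image catalyst is used if it proves opposite.

Step 1
Reactants: 1 1-(2,6-dihydroxy-4-methoxyphenyl)ethan-1-one; 2 2-bromo-1,1-diethoxyethane
Product: 3 1-[2-(2,2-diethoxyethoxy)-6-hydroxy-4-methoxyphenyl]ethan-1-one
Conditions: K2CO3, DMF, 80 °C
Reagents that add atoms: none
Why: Williamson O-alkylation, in which the remaining phenol is locked in a hydrogen bond to the acetyl carbonyl and should therefore stop the reaction at the mono-ether.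

Step 2
Reactants: 3 1-[2-(2,2-diethoxyethoxy)-6-hydroxy-4-methoxyphenyl]ethan-1-one
Product: 4 1-(6-hydroxy-4-methoxy-1-benzofuran-7-yl)ethan-1-one
Conditions: Amberlyst-15, PhCl, 120 °C
Reagents that add atoms: none
Why: Acid-catalysed cyclodehydration of an aryloxyacetaldehyde acetal (intramolecular Friedel–Crafts attack of the oxocarbenium ion on the only free ortho carbon, then loss of ethanol) should give the benzofuran with the acetyl group at C7.

Step 3
Reactants: 4 1-(6-hydroxy-4-methoxy-1-benzofuran-7-yl)ethan-1-one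
Product: 5 1-[4-methoxy-6-(methoxymethoxy)-1-benzofuran-7-yl]ethan-1-one
Conditions: MOMCl, iPr2NEt, CH2Cl2, 0 °C to rt
Reagents that add atoms: chloromethyl methyl ether COCCl
Why: MOM etherification masks the chelated phenol, which would otherwise add to the later enone and consume the bases used.

Step 4
Reactants: 5 1-[4-methoxy-6-(methoxymethoxy)-1-benzofuran-7-yl]ethan-1-one
Product: 7 4-methoxy-6-(methoxymethoxy)-7-{1-[(trimethylsilyl)oxy]ethenyl}-1-benzofuran, via lithium enolate 6 (not isolated)
Conditions: LiN(SiMe3)2, THF, −78 °C; then Me3SiCl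
Reagents that add atoms: chlorotrimethylsilane C[Si](C)(C)Cl
Why: Deprotonation at the only enolisable position and O-silylation give the enol silane needed for the Mukaiyama–Michael reaction.

Step 5
Reactants: 7 4-methoxy-6-(methoxymethoxy)-7-{1-[(trimethylsilyl)oxy]ethenyl}-1-benzofuran; 8 (2E)-3-phenylprop-2-enal
Product: 9 (3R)-5-[4-methoxy-6-(methoxymethoxy)-1-benzofuran-7-yl]-5-oxo-3-phenylpentanal
Conditions: (2S,5S)-5-benzyl-2-tert-butyl-3-methylimidazolidin-4-one (20 mol %), 2,4-dinitrobenzenesulfonic acid (20 mol %), wet t-BuOH/i-PrOH, −20 °C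
Reagents that add atoms: none
Why: Iminium-catalysed Mukaiyama–Michael addition of an aryl ketone enol silane to an enal, in which the benzyl and tert-butyl groups of the catalyst shield one face of the (E)-iminium ion so that the phenyl-bearing centre should form as (R).

Step 6
Reactants: 9 (3R)-5-[4-methoxy-6-(methoxymethoxy)-1-benzofuran-7-yl]-5-oxo-3-phenylpentanal
Product: 10 (3R,5Z)-6-iodo-1-[4-methoxy-6-(methoxymethoxy)-1-benzofuran-7-yl]-3-phenylhept-5-en-1-one
Conditions: EtPPh3I, n-BuLi, THF, rt; I2, −78 °C; NaN(SiMe3)2, −20 °C; then 9, −78 °C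
Reagents that add atoms: ethyltriphenylphosphonium iodide CC[P+](c1ccccc1)(c1ccccc1)c1ccccc1.[I-]; iodine II
Why: Stork–Zhao-type Wittig olefination with the α-iodo ylide should react at the aldehyde and not at the hindered aryl ketone and give the (Z)-2-iodoalkene, the geometry in which iodine and the chain are cis as the ring closure requires.

Step 7
Reactants: 11 4-methylpent-3-en-1-ol
Product: 12 4-methylpent-3-enal
Conditions: Dess–Martin periodinane, pyridine, CH2Cl2, 0 °C
Reagents that add atoms: none
Why: Buffered Dess–Martin oxidation should give the β,γ-unsaturated aldehyde without migration of the double bond, and the aldehyde is used at once.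

Step 8
Reactants: 10 (3R,5Z)-6-iodo-1-[4-methoxy-6-(methoxymethoxy)-1-benzofuran-7-yl]-3-phenylhept-5-en-1-one; 12 4-methylpent-3-enal
Product: 16 (2E,3S,5Z)-6-iodo-1-[4-methoxy-6-(methoxymethoxy)-1-benzofuran-7-yl]-2-(4-methylpent-3-en-1-ylidene)-3-phenylhept-5-en-1-one, via lithium enolate 13 (not isolated), via lithium aldolate 14 (not isolated), via mesylate 15 (not isolated)
Conditions: LiN(SiMe3)2, THF, −78 °C; 12; then MsCl, −78 to 0 °C; then DBU, 0 °C
Reagents that add atoms: none
Why: Aldol addition of the lithium enolate, O-mesylation of the aldolate and E1cB elimination (aldol condensation) should give the trisubstituted enone, the (E)-isomer with the side chain trans to the aroyl group being expected to predominate on thermodynamic grounds.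

Step 9
Reactants: 16 (2E,3S,5Z)-6-iodo-1-[4-methoxy-6-(methoxymethoxy)-1-benzofuran-7-yl]-2-(4-methylpent-3-en-1-ylidene)-3-phenylhept-5-en-1-one
Product: 17 [4-methoxy-6-(methoxymethoxy)-1-benzofuran-7-yl][(1R,2S,6R)-3-methyl-2-(3-methylbut-2-en-1-yl)-6-phenylcyclohex-3-en-1-yl]methanone
Conditions: Bu3SnH (syringe pump), AIBN, PhH (0.005 M), 80 °C
Reagents that add atoms: none
Why: The tributyltin radical abstracts iodine to give a σ-vinyl radical at the methyl-bearing carbon, which adds to the β-carbon of the enone, and the resulting α-keto radical takes hydrogen from Bu3SnH. The closest known reaction type is the tin-hydride vinyl-radical cyclisation onto an α-substituted enone or acrylate, an intramolecular Giese addition in the endo mode. The cyclohexene closes by 6-endo-trig attack, because the fully substituted α-carbon disfavours 5-exo closure and any 5-exo radical can still funnel to the same stabilised α-keto radical by homoallyl–cyclopropylcarbinyl rearrangement. C2 is controlled by the C6 centre: in the chair-like transition state of the (E)-enone the C2 side chain must become pseudo-axial, so the C6 phenyl group takes the pseudo-equatorial position to avoid a 1,3-diaxial clash, which places the prenyl group trans to phenyl. C1 is set when hydrogen is delivered to the α-keto radical anti to the pseudo-axial C2 chain, which puts the aroyl group equatorial, cis to prenyl and trans to phenyl; this is also the expected thermodynamic arrangement, so mild base equilibration should correct a C1 epimer. The step needs ring closure to outrun reduction of the vinyl radical, which high dilution and slow addition of Bu3SnH secure, and attack at the β-carbon, which the polarity match between the nucleophilic vinyl radical and the electron-poor enone secures.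

Step 10
Reactants: 17 [4-methoxy-6-(methoxymethoxy)-1-benzofuran-7-yl][(1R,2S,6R)-3-methyl-2-(3-methylbut-2-en-1-yl)-6-phenylcyclohex-3-en-1-yl]methanone
Product: 18 (6-hydroxy-4-methoxy-1-benzofuran-7-yl)[(1R,2S,6R)-3-methyl-2-(3-methylbut-2-en-1-yl)-6-phenylcyclohex-3-en-1-yl]methanone
Conditions: 3 M HCl, MeOH, 40 °C
Reagents that add atoms: none
Why: Acid-catalysed acetal exchange removes the MOM group, assisted by the ortho carbonyl, under conditions expected to leave the trisubstituted alkenes and the C1 configuration untouched.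

Compound list
1 | 1-(2,6-dihydroxy-4-methoxyphenyl)ethan-1-one | CC(=O)c1c(O)cc(OC)cc1O | starting material
2 | 2-bromo-1,1-diethoxyethane | CCOC(CBr)OCC | starting material
3 | 1-[2-(2,2-diethoxyethoxy)-6-hydroxy-4-methoxyphenyl]ethan-1-one | CCOC(COc1cc(OC)cc(O)c1C(C)=O)OCC | intermediate
4 | 1-(6-hydroxy-4-methoxy-1-benzofuran-7-yl)ethan-1-one | CC(=O)c1c(O)cc(OC)c2ccoc12 | intermediate
5 | 1-[4-methoxy-6-(methoxymethoxy)-1-benzofuran-7-yl]ethan-1-one | CC(=O)c1c(OCOC)cc(OC)c2ccoc12 | intermediate
6 | lithium 1-[4-methoxy-6-(methoxymethoxy)-1-benzofuran-7-yl]ethen-1-olate (lithium enolate of 5, formed in the flask) | [Li+].[O-]C(=C)c1c(OCOC)cc(OC)c2ccoc12 | intermediate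
7 | 4-methoxy-6-(methoxymethoxy)-7-{1-[(trimethylsilyl)oxy]ethenyl}-1-benzofuran | C=C(O[Si](C)(C)C)c1c(OCOC)cc(OC)c2ccoc12 | intermediate
8 | (2E)-3-phenylprop-2-enal (cinnamaldehyde) | O=C/C=C/c1ccccc1 | starting material
9 | (3R)-5-[4-methoxy-6-(methoxymethoxy)-1-benzofuran-7-yl]-5-oxo-3-phenylpentanal | O=CC[C@H](CC(=O)c1c(OCOC)cc(OC)c2ccoc12)c1ccccc1 | intermediate
10 | (3R,5Z)-6-iodo-1-[4-methoxy-6-(methoxymethoxy)-1-benzofuran-7-yl]-3-phenylhept-5-en-1-one | C/C(I)=C/C[C@H](CC(=O)c1c(OCOC)cc(OC)c2ccoc12)c1ccccc1 | intermediate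
11 | 4-methylpent-3-en-1-ol | CC(C)=CCCO | starting material
12 | 4-methylpent-3-enal | CC(C)=CCC=O | intermediate
13 | lithium (3R,5Z)-6-iodo-1-[4-methoxy-6-(methoxymethoxy)-1-benzofuran-7-yl]-3-phenylhepta-1,5-dien-1-olate (lithium enolate of 10, enolate geometry not defined, formed in the flask) | C/C(I)=C/C[C@H](C=C([O-])c1c(OCOC)cc(OC)c2ccoc12)c1ccccc1.[Li+] | intermediate
14 | lithium alkoxide of (3R,5Z)-2-(1-hydroxy-4-methylpent-3-en-1-yl)-6-iodo-1-[4-methoxy-6-(methoxymethoxy)-1-benzofuran-7-yl]-3-phenylhept-5-en-1-one (diastereomer mixture at C2 and the carbinol carbon, formed in the flask) | C/C(I)=C/C[C@H](C(C([O-])CC=C(C)C)C(=O)c1c(OCOC)cc(OC)c2ccoc12)c1ccccc1.[Li+] | intermediate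
15 | 1-{(3R,5Z)-6-iodo-1-[4-methoxy-6-(methoxymethoxy)-1-benzofuran-7-yl]-1-oxo-3-phenylhept-5-en-2-yl}-4-methylpent-3-en-1-yl methanesulfonate (diastereomer mixture, formed in the flask) | C/C(I)=C/C[C@H](C(C(OS(C)(=O)=O)CC=C(C)C)C(=O)c1c(OCOC)cc(OC)c2ccoc12)c1ccccc1 | intermediate
16 | (2E,3S,5Z)-6-iodo-1-[4-methoxy-6-(methoxymethoxy)-1-benzofuran-7-yl]-2-(4-methylpent-3-en-1-ylidene)-3-phenylhept-5-en-1-one | C/C(I)=C/C[C@H](/C(=C\CC=C(C)C)C(=O)c1c(OCOC)cc(OC)c2ccoc12)c1ccccc1 | intermediate
17 | [4-methoxy-6-(methoxymethoxy)-1-benzofuran-7-yl][(1R,2S,6R)-3-methyl-2-(3-methylbut-2-en-1-yl)-6-phenylcyclohex-3-en-1-yl]methanone | COc1cc(OCOC)c(C(=O)[C@@H]2[C@H](CC=C(C)C)C(C)=CC[C@H]2c2ccccc2)c2occc12 | intermediate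
18 | (6-hydroxy-4-methoxy-1-benzofuran-7-yl)[(1R,2S,6R)-3-methyl-2-(3-methylbut-2-en-1-yl)-6-phenylcyclohex-3-en-1-yl]methanone | COc1cc(O)c(C(=O)[C@@H]2[C@H](CC=C(C)C)C(C)=CC[C@H]2c2ccccc2)c2occc12 | target

Total step count: 10. Longest linear sequence: 9 steps (steps 1 to 6 and 8 to 10; step 7 is a one-step side branch).

Steps most likely to fail

Step 9 (key ring closure). The vinyl radical may be reduced before it cyclises, may close onto the phenyl ring or in the 5-exo mode, and facial selectivity at C2 may be eroded if the enone isomerises under the radical conditions. The fallback replaces the radical chain by a two-electron organometallic closure of the same bond. Compound 16 is treated with stoichiometric zerovalent nickel, Ni(COD)2, and Et3N in MeCN/DMF at room temperature. Oxidative addition gives a vinylnickel iodide that adds 1,4 to the enone, and protonation of the nickel enolate on work-up gives 17. The fallback sets out from 16 and returns at 17 and forms no new compound (F0).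

Step 8 (aldol condensation). The enolisable aldehyde may transfer a proton to the enolate, the new double bond may migrate into conjugation with the side-chain alkene under DBU, and an E/Z mixture may form. The fallback leaves the side-chain alkene out until the end. Enolate 13, made from 10, is added to 3,3-dimethoxypropanal to give the β-hydroxy ketone (3R,5Z)-2-(1-hydroxy-3,3-dimethoxypropyl)-6-iodo-1-[4-methoxy-6-(methoxymethoxy)-1-benzofuran-7-yl]-3-phenylhept-5-en-1-one F1. MsCl/Et3N then gives the enone (2E,3S,5Z)-2-(3,3-dimethoxypropylidene)-6-iodo-1-[4-methoxy-6-(methoxymethoxy)-1-benzofuran-7-yl]-3-phenylhept-5-en-1-one F2. The tin-hydride cyclisation of step 9 gives the cyclohexene acetal [(1R,2S,6R)-2-(2,2-dimethoxyethyl)-3-methyl-6-phenylcyclohex-3-en-1-yl][4-methoxy-6-(methoxymethoxy)-1-benzofuran-7-yl]methanone F3. Aqueous HCl in THF removes the acetal and the MOM group to give the hydroxy aldehyde 2-[(1S,5R,6R)-6-(6-hydroxy-4-methoxy-1-benzofuran-7-carbonyl)-2-methyl-5-phenylcyclohex-2-en-1-yl]acetaldehyde F4. Wittig olefination with excess isopropylidenetriphenylphosphorane (from isopropyltriphenylphosphonium iodide and n-BuLi) gives 18. The fallback sets out from 10 and returns at 18.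

Step 5 (asymmetric Mukaiyama–Michael addition). The hindered enol silane may add slowly, may be protodesilylated back to 5, and the enantioselectivity may be eroded. The fallback sets the phenyl-bearing centre by iridium-catalysed branched-selective allylic alkylation instead. Compound 7 and cinnamyl methyl carbonate, with [Ir(cod)Cl]2, a chiral phosphoramidite ligand, CsF and ZnF2, give the β-vinyl ketone (3S)-1-[4-methoxy-6-(methoxymethoxy)-1-benzofuran-7-yl]-3-phenylpent-4-en-1-one F5. Hydroboration with 9-BBN and oxidation with NaBO3 give the primary alcohol (3R)-5-hydroxy-1-[4-methoxy-6-(methoxymethoxy)-1-benzofuran-7-yl]-3-phenylpentan-1-one F6, and Dess–Martin oxidation gives 9. The fallback sets out from 7 and returns at 9.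

Further compounds
F0 | step 9 | none | none
F1 | step 8 | (3R,5Z)-2-(1-hydroxy-3,3-dimethoxypropyl)-6-iodo-1-[4-methoxy-6-(methoxymethoxy)-1-benzofuran-7-yl]-3-phenylhept-5-en-1-one (diastereomer mixture at C2 and the carbinol carbon) | C/C(I)=C/C[C@H](C(C(O)CC(OC)OC)C(=O)c1c(OCOC)cc(OC)c2ccoc12)c1ccccc1
F2 | step 8 | (2E,3S,5Z)-2-(3,3-dimethoxypropylidene)-6-iodo-1-[4-methoxy-6-(methoxymethoxy)-1-benzofuran-7-yl]-3-phenylhept-5-en-1-one | C/C(I)=C/C[C@H](/C(=C\CC(OC)OC)C(=O)c1c(OCOC)cc(OC)c2ccoc12)c1ccccc1
F3 | step 8 | [(1R,2S,6R)-2-(2,2-dimethoxyethyl)-3-methyl-6-phenylcyclohex-3-en-1-yl][4-methoxy-6-(methoxymethoxy)-1-benzofuran-7-yl]methanone | COc1cc(OCOC)c(C(=O)[C@@H]2[C@H](CC(OC)OC)C(C)=CC[C@H]2c2ccccc2)c2occc12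
F4 | step 8 | 2-[(1S,5R,6R)-6-(6-hydroxy-4-methoxy-1-benzofuran-7-carbonyl)-2-methyl-5-phenylcyclohex-2-en-1-yl]acetaldehyde | COc1cc(O)c(C(=O)[C@@H]2[C@H](CC=O)C(C)=CC[C@H]2c2ccccc2)c2occc12
F5 | step 5 | (3S)-1-[4-methoxy-6-(methoxymethoxy)-1-benzofuran-7-yl]-3-phenylpent-4-en-1-one | C=C[C@H](CC(=O)c1c(OCOC)cc(OC)c2ccoc12)c1ccccc1
F6 | step 5 | (3R)-5-hydroxy-1-[4-methoxy-6-(methoxymethoxy)-1-benzofuran-7-yl]-3-phenylpentan-1-one | OCC[C@H](CC(=O)c1c(OCOC)cc(OC)c2ccoc12)c1ccccc1
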